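**Retrosynthetic overview**
1. No ring is built: ring A (the phenol half) and ring B (the acid half) both come intact from one cheap fragrance chemical, methyl 2,4-dihydroxy-3,6-dimethylbenzoate (1).
2. Ring A: the free C5 position of 1 is formylated (2) and the formyl group is reduced to methyl, giving phenol 3.
3. Ring B: C5 of 1 is chlorinated (4); 4-O-tosylation (5) and 2-O-methylation (6) follow in one flask, and KOH then removes both the methyl ester and the tosylate to give hydroxy acid 7.
4. Key disconnection: the depside C(acyl)–O(aryl) bond, made last and without protecting groups from 7 and 3, through O-acylisourea 8 and para-oxoketene 9, to give target 10.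
5. There is no stereochemistry to set.

Assumption: the target has no stereocentre and no configurationally stable axis, so it is achiral and "single enantiomer" is taken to mean the one constitution drawn.
Numbering note: ring B compounds are numbered from the carboxyl carbon (C1) with the ortho oxygen at C2, as in 1. By lowest-locant rules the acyl group of 10 is 3-chloro-4-hydroxy-6-methoxy-2,5-dimethylbenzoyl.

**Route**

Step 1
Reactants: 1 methyl 2,4-dihydroxy-3,6-dimethylbenzoate
Product: 2 methyl 5-formyl-2,4-dihydroxy-3,6-dimethylbenzoate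
Conditions: Cl2CHOMe (1.5 equiv), TiCl4 (3 equiv), CH2Cl2, −10 °C to rt; then ice/1 M HCl
Reagents that add atoms: dichloromethyl methyl ether, COC(Cl)Cl; water, O
Why: Rieche formylation (electrophilic aromatic substitution): C5 is the only unsubstituted ring position and is ortho to the 4-OH and para to the 2-OH, so the TiCl4-activated reagent attacks there and aqueous work-up hydrolyses the chloro(methoxy)methyl group to the aldehyde.

Step 2
Reactants: 2 methyl 5-formyl-2,4-dihydroxy-3,6-dimethylbenzoate
Product: 3 methyl 2,4-dihydroxy-3,5,6-trimethylbenzoate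
Conditions: Et3SiH (3 equiv), TFA, CH2Cl2, 0 °C to rt
Reagents that add atoms: none
Why: Ionic hydrogenation: TFA protonates the aldehyde, the benzylic cations stabilised by the ortho and para hydroxyls take up hydride from Et3SiH twice, and the ester and phenols are untouched.

Step 3
Reactants: 1 methyl 2,4-dihydroxy-3,6-dimethylbenzoate
Product: 4 methyl 5-chloro-2,4-dihydroxy-3,6-dimethylbenzoate
Conditions: SO2Cl2 (1.05 equiv), CH2Cl2, 0 °C to rt, dark
Reagents that add atoms: sulfuryl chloride, O=S(=O)(Cl)Cl
Why: Electrophilic aromatic chlorination: the single free position C5, activated by the ortho 4-OH and para 2-OH, takes up one chlorine, and one equivalent of reagent avoids chlorodienone formation.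

Step 4
Reactants: 4 methyl 5-chloro-2,4-dihydroxy-3,6-dimethylbenzoate
Product: 6 methyl 5-chloro-2-methoxy-3,6-dimethyl-4-[(4-methylbenzenesulfonyl)oxy]benzoate, via 4-O-tosylate 5 (not isolated)
Conditions: TsCl (1.05 equiv), K2CO3 (1.2 equiv), DMF, 0 °C to rt; then MeI (4 equiv), K2CO3 (2.5 equiv), 45 °C
Reagents that add atoms: 4-methylbenzenesulfonyl chloride, Cc1ccc(cc1)S(Cl)(=O)=O; iodomethane, CI
Why: O-sulfonylation followed by Williamson O-methylation (SN2) in one flask: the 4-OH is the more acidic and is not tied up in the hydrogen bond that holds the 2-OH to the ester carbonyl, so TsCl goes on O4 first, and the inert tosylate leaves only the 2-OH for MeI under the more forcing second stage.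

Step 5
Reactants: 6 methyl 5-chloro-2-methoxy-3,6-dimethyl-4-[(4-methylbenzenesulfonyl)oxy]benzoate
Product: 7 5-chloro-4-hydroxy-2-methoxy-3,6-dimethylbenzoic acid
Conditions: KOH (10 equiv), DMSO/H2O (4:1), 90 °C; then 1 M HCl, 0 °C
Reagents that add atoms: potassium hydroxide, [K+].[OH-]
Why: Alkaline hydrolysis: hydroxide in wet DMSO cleaves the aryl tosylate at sulfur and the di-ortho-substituted methyl ester (saponification, helped by SN2 attack at the ester methyl), and cold acidification frees the acid without acid-induced decarboxylation.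

Step 6
Reactants: 7 5-chloro-4-hydroxy-2-methoxy-3,6-dimethylbenzoic acid; 3 methyl 2,4-dihydroxy-3,5,6-trimethylbenzoate
Product: 10 methyl 4-[(5-chloro-4-hydroxy-2-methoxy-3,6-dimethylbenzoyl)oxy]-2-hydroxy-3,5,6-trimethylbenzoate, via O-acylisourea 8 (not isolated), via para-oxoketene 9 (not isolated)
Conditions: 3 (2.5 equiv), DIC (1.3 equiv), iPr2NEt (1.0 equiv), MeCN, 0 °C to rt, 7 added over 4 h by syringe pump; then 0.5 M HCl; excess 3 recovered
Reagents that add atoms: none
Why: Proposed new method: carbodiimide-triggered elimination–addition (E1cB) acyl transfer, in which the acid adds to DIC to give O-acylisourea 8 (phenols do not add to carbodiimides), the carbonyl of 8 is shielded from ordinary addition–elimination by the ortho methyl and methoxy groups, but its free para-OH (acidified by the ortho chlorine) passes its proton to the isourea nitrogen or the amine and expels N,N'-diisopropylurea by 1,6-elimination to give para-oxoketene 9, whose sp carbon projects beyond the ortho groups and is captured by the 4-OH of 3 (the more acidic hydroxyl; the 2-OH is locked by its hydrogen bond to the ester), re-aromatising ring B with its 4-OH free, while slow addition of 7 to excess 3 holds back self-esterification; the closest known reaction types are the dissociative E1cB hydrolysis of aryl 4-hydroxybenzoates through para-oxoketenes, salicylate ester formation by phenol capture of ortho-quinoketenes, and Steglich-type carbodiimide esterification.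

**Compound list**
1 | methyl 2,4-dihydroxy-3,6-dimethylbenzoate | COC(=O)c1c(C)cc(O)c(C)c1O | starting material
2 | methyl 5-formyl-2,4-dihydroxy-3,6-dimethylbenzoate | COC(=O)c1c(C)c(C=O)c(O)c(C)c1O | intermediate
3 | methyl 2,4-dihydroxy-3,5,6-trimethylbenzoate | COC(=O)c1c(C)c(C)c(O)c(C)c1O | intermediate
4 | methyl 5-chloro-2,4-dihydroxy-3,6-dimethylbenzoate | COC(=O)c1c(C)c(Cl)c(O)c(C)c1O | intermediate
5 | methyl 5-chloro-2-hydroxy-3,6-dimethyl-4-[(4-methylbenzenesulfonyl)oxy]benzoate | COC(=O)c1c(C)c(Cl)c(OS(=O)(=O)c2ccc(C)cc2)c(C)c1O | intermediate (not isolated)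
6 | methyl 5-chloro-2-methoxy-3,6-dimethyl-4-[(4-methylbenzenesulfonyl)oxy]benzoate | COC(=O)c1c(C)c(Cl)c(OS(=O)(=O)c2ccc(C)cc2)c(C)c1OC | intermediate
7 | 5-chloro-4-hydroxy-2-methoxy-3,6-dimethylbenzoic acid | OC(=O)c1c(C)c(Cl)c(O)c(C)c1OC | intermediate
8 | N,N'-diisopropyl-O-(5-chloro-4-hydroxy-2-methoxy-3,6-dimethylbenzoyl)isourea | CC(C)N=C(NC(C)C)OC(=O)c1c(C)c(Cl)c(O)c(C)c1OC | intermediate (not isolated)
9 | 2-chloro-5-methoxy-3,6-dimethyl-4-(oxomethylidene)cyclohexa-2,5-dien-1-one | COC1=C(C)C(=O)C(Cl)=C(C)C1=C=O | intermediate (not isolated)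
10 | methyl 4-[(5-chloro-4-hydroxy-2-methoxy-3,6-dimethylbenzoyl)oxy]-2-hydroxy-3,5,6-trimethylbenzoate | COC(=O)c1c(C)c(C)c(OC(=O)c2c(C)c(Cl)c(O)c(C)c2OC)c(C)c1O | target

**Step count**
Total steps: 6.
Longest linear sequence: 4 (steps 3, 4, 5, 6 from 1). The ring A branch is 2 steps before the coupling.

**Steps most likely to fail, with fallbacks**

Step 6 (the proposed new coupling). The risks are self-esterification of the ketene by ring B phenols and capture of the ketene by the urea. The fallback uses known chemistry, sets out from 7 and comes back at 10. The free 4-OH of 7 is capped with Ac2O, pyridine and catalytic DMAP (aqueous work-up hydrolyses the mixed anhydride) to give 4-(acetyloxy)-5-chloro-2-methoxy-3,6-dimethylbenzoic acid F1. F1 and 3 are condensed with trifluoroacetic anhydride in toluene at rt, the classical mixed-anhydride/acylium esterification for di-ortho-substituted depsides, to give methyl 4-{[4-(acetyloxy)-5-chloro-2-methoxy-3,6-dimethylbenzoyl]oxy}-2-hydroxy-3,5,6-trimethylbenzoate F2. The unhindered aryl acetate of F2 is then removed with NH3 in MeOH at 0 °C, which leaves the doubly shielded depside ester and the methyl ester alone and gives 10.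

Step 5 (saponification of a shielded ester whose ring becomes a phenoxide once the tosylate falls). The fallback sets out from 6 and comes back at 7. The ester methyl is removed by SN2 attack of iodide (LiI, pyridine, reflux; then dilute HCl), which does not need access to the shielded carbonyl, to give 5-chloro-2-methoxy-3,6-dimethyl-4-[(4-methylbenzenesulfonyl)oxy]benzoic acid F3. The tosylate of F3 is then cleaved on its own with KOH in MeOH/H2O at reflux, and cold acidification gives 7.

Step 4 (one-flask regioselective tosylation and hindered methylation). The fallback sets out from 4 and comes back at 7, bypassing steps 4 and 5, with an ether mask that survives saponification and isolated intermediates. Allyl bromide and K2CO3 in acetone give methyl 5-chloro-2-hydroxy-3,6-dimethyl-4-(prop-2-en-1-yloxy)benzoate F4, whose regiochemistry is checked. MeI and K2CO3 in DMF at 50 °C give methyl 5-chloro-2-methoxy-3,6-dimethyl-4-(prop-2-en-1-yloxy)benzoate F5. KOH in wet DMSO at 90 °C saponifies the ester on a ring that carries no phenoxide and gives 5-chloro-2-methoxy-3,6-dimethyl-4-(prop-2-en-1-yloxy)benzoic acid F6. Pd(PPh3)4 (zerovalent palladium) with morpholine in THF at rt then removes the allyl group under neutral conditions and gives 7.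

**Further compounds**
F1 | step 6 | 4-(acetyloxy)-5-chloro-2-methoxy-3,6-dimethylbenzoic acid | OC(=O)c1c(C)c(Cl)c(OC(C)=O)c(C)c1OC
F2 | step 6 | methyl 4-{[4-(acetyloxy)-5-chloro-2-methoxy-3,6-dimethylbenzoyl]oxy}-2-hydroxy-3,5,6-trimethylbenzoate | COC(=O)c1c(C)c(C)c(OC(=O)c2c(C)c(Cl)c(OC(C)=O)c(C)c2OC)c(C)c1O
F3 | step 5 | 5-chloro-2-methoxy-3,6-dimethyl-4-[(4-methylbenzenesulfonyl)oxy]benzoic acid | OC(=O)c1c(C)c(Cl)c(OS(=O)(=O)c2ccc(C)cc2)c(C)c1OC
F4 | step 4 | methyl 5-chloro-2-hydroxy-3,6-dimethyl-4-(prop-2-en-1-yloxy)benzoate | COC(=O)c1c(C)c(Cl)c(OCC=C)c(C)c1O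
F5 | step 4 | methyl 5-chloro-2-methoxy-3,6-dimethyl-4-(prop-2-en-1-yloxy)benzoate | COC(=O)c1c(C)c(Cl)c(OCC=C)c(C)c1OC
F6 | step 4 | 5-chloro-2-methoxy-3,6-dimethyl-4-(prop-2-en-1-yloxy)benzoic acid | OC(=O)c1c(C)c(Cl)c(OCC=C)c(C)c1OC
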